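**Strategy.** The side chain is two isoprenoid C5 units joined at C4–C5. The carbinol carbon C5 sits between two almost identical methallyl-type arms (C6–C7(Me)=C8 and C4–C3(Me)=C2), so ketone reduction cannot set it and the aldehyde precursors are β,γ-unsaturated. The route inverts polarity: C5 enters as a configurationally defined α-lithiated carbamate of isoprenol and C4 as the boron-bound CH2 of an (E)-allylic boronate. One lithiation–borylation operation forms C4–C5 by stereospecific 1,2-metallate rearrangement, fixes 5S and leaves both alkenes in place; boron is then exchanged for OH. The precursor pair is a C5 carbamate and a C5 boronate; the benzophenone is attached last through O–C1.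

Key step: step 5

Remark: the side chain is numbered C1 (OCH2) to C8 (=CH2); with the priorities OH > C4 arm > C6 arm > H the target is 2E,5S. (+)-Sparteine and 2,4,6-trihydroxybenzophenone are taken as commercial.

Step 1
Reactants: 1 3-methylbut-3-en-1-ol
Product: 2 3-methylbut-3-en-1-yl N,N-diisopropylcarbamate
Conditions: NaH, THF, 0 °C; then iPr2NCOCl, reflux
Reagents that add atoms: N,N-diisopropylcarbamoyl chloride, CC(C)N(C(C)C)C(=O)Cl
Why: O-acylation of the sodium alkoxide by the carbamoyl chloride (carbamate formation) should install the group that later directs α-lithiation and serves as the leaving group, the 1,1-disubstituted alkene being inert.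

Step 2
Reactants: 3 but-2-yn-1-ol
Product: 4 tert-butyl(but-2-yn-1-yloxy)dimethylsilane
Conditions: TBSCl, imidazole, CH2Cl2, 0 °C → rt
Reagents that add atoms: tert-butyldimethylsilyl chloride, CC(C)(C)[Si](C)(C)Cl
Why: Standard imidazole-mediated silylation of a primary alcohol (silyl ether protection) should mask the C1 oxygen against the organolithium steps.

Step 3
Reactants: 4 tert-butyl(but-2-yn-1-yloxy)dimethylsilane
Product: 5 tert-butyldimethyl{[(2Z)-3-(4,4,5,5-tetramethyl-1,3,2-dioxaborolan-2-yl)but-2-en-1-yl]oxy}silane
Conditions: B2pin2, CuCl (cat.), PCy3 (cat.), NaOt-Bu (cat.), MeOH, toluene, rt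
Reagents that add atoms: bis(pinacolato)diboron, CC1(C)OB(OC1(C)C)B1OC(C)(C)C(C)(C)O1
Why: Copper-catalysed formal hydroboration (syn-borylcupration, then protonolysis of C–Cu by MeOH with retention) should place boron on the methyl-bearing carbon distal to the propargylic oxygen and cis to the new H, which fixes the future C4 position trans to C1.

Step 4
Reactants: 5 tert-butyldimethyl{[(2Z)-3-(4,4,5,5-tetramethyl-1,3,2-dioxaborolan-2-yl)but-2-en-1-yl]oxy}silane
Product: 7 tert-butyldimethyl{[(2E)-3-methyl-4-(4,4,5,5-tetramethyl-1,3,2-dioxaborolan-2-yl)but-2-en-1-yl]oxy}silane, via chloromethyl boronate complex 6 (not isolated)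
Conditions: BrCH2Cl, n-BuLi, THF, −78 °C → rt
Reagents that add atoms: bromochloromethane, ClCBr
Why: In a Matteson homologation, chloromethyllithium formed in situ adds to boron and the alkenyl group shifts 1,2 with loss of chloride on warming, which should insert C4 with retention of the alkene geometry.

Step 5
Reactants: 2 3-methylbut-3-en-1-yl N,N-diisopropylcarbamate; 7 tert-butyldimethyl{[(2E)-3-methyl-4-(4,4,5,5-tetramethyl-1,3,2-dioxaborolan-2-yl)but-2-en-1-yl]oxy}silane
Product: 11 (4S,6E)-8-[(tert-butyldimethylsilyl)oxy]-2,6-dimethylocta-1,6-dien-4-ol, via lithiated carbamate 8 (not isolated), via boronate complex 9 (not isolated), via secondary boronic ester 10 (not isolated)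
Conditions: s-BuLi, (+)-sparteine, Et2O, −78 °C; then 7, −78 °C; MgBr2·OEt2, −78 °C → reflux; then NaOH, H2O2, THF/H2O, 0 °C → rt
Reagents that add atoms: hydrogen peroxide, OO
Why: s-BuLi·(+)-sparteine, held at the carbamate C=O, should remove the pro-R hydrogen of the OCH2 group (C5) to give the configurationally stable (R)-lithio carbamate 8, which 7 borylates with retention to give ate complex 9; on warming with MgBr2 the boron-bound CH2 (C4) shifts from boron to C5 anti-periplanar to the departing carbamate (1,2-metallate rearrangement, inversion at C5) to give (S)-boronic ester 10, and alkaline H2O2 replaces boron by OH with retention. The closest known reaction type is the lithiation–borylation–oxidation of primary alkyl diisopropylcarbamates with pinacol boronic esters, a sparteine-mediated relative of the Matteson homologation. No ring is closed. The single new stereocentre C5 is controlled by the chiral diamine in the enantiotopos-selective deprotonation (reagent control) and is then carried through three stereospecific events (retention, inversion, retention), so 5S follows from the use of (+)-sparteine. The step needs α-lithiation at C5 in preference to the allylic C6–H and methyl C–H bonds, which the chelating carbamate secures, and migration of the allyl group through its boron-bound carbon without allylic transposition or E/Z change, which the concerted 1,2-shift of a primary CH2–B terminus secures, as in chloromethyllithium homologations of allylic boronates; carbon migration in preference to oxygen migration is favoured by the pinacol ester and MgBr2.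

Step 6
Reactants: 11 (4S,6E)-8-[(tert-butyldimethylsilyl)oxy]-2,6-dimethylocta-1,6-dien-4-ol
Product: 12 (2E,5S)-3,7-dimethylocta-2,7-diene-1,5-diol
Conditions: TBAF, THF, 0 °C → rt
Reagents that add atoms: none
Why: Fluoride-induced cleavage of the Si–O bond (silyl ether deprotection) should free the primary allylic alcohol without touching the alkenes or C5.

Step 7
Reactants: 12 (2E,5S)-3,7-dimethylocta-2,7-diene-1,5-diol; 13 2,4,6-trihydroxybenzophenone
Product: 14 (2,6-dihydroxy-4-{[(2E,5S)-5-hydroxy-3,7-dimethylocta-2,7-dien-1-yl]oxy}phenyl)(phenyl)methanone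
Conditions: PPh3, DIAD, THF, 0 °C → rt
Reagents that add atoms: none
Why: In a Mitsunobu etherification the primary allylic alcohol should be activated far faster than the hindered secondary C5–OH and be displaced by SN2 at C1 by the 4-OH of 13, the most acidic and least hindered phenol (the 2- and 6-OH are hydrogen-bonded to and shielded by the benzoyl group), so neither C5 nor the alkene geometry is affected.

**Compound list**

1 | 3-methylbut-3-en-1-ol | C=C(C)CCO | starting material
2 | 3-methylbut-3-en-1-yl N,N-diisopropylcarbamate | C=C(C)CCOC(=O)N(C(C)C)C(C)C | intermediate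
3 | but-2-yn-1-ol | CC#CCO | starting material
4 | tert-butyl(but-2-yn-1-yloxy)dimethylsilane | CC#CCO[Si](C)(C)C(C)(C)C | intermediate
5 | tert-butyldimethyl{[(2Z)-3-(4,4,5,5-tetramethyl-1,3,2-dioxaborolan-2-yl)but-2-en-1-yl]oxy}silane | C/C(=C\CO[Si](C)(C)C(C)(C)C)B1OC(C)(C)C(C)(C)O1 | intermediate
6 | lithium (chloromethyl){(2Z)-4-[(tert-butyldimethylsilyl)oxy]but-2-en-2-yl}(pinacolato)borate | [Li+].C/C(=C\CO[Si](C)(C)C(C)(C)C)[B-]1(CCl)OC(C)(C)C(C)(C)O1 | intermediate (not isolated)
7 | tert-butyldimethyl{[(2E)-3-methyl-4-(4,4,5,5-tetramethyl-1,3,2-dioxaborolan-2-yl)but-2-en-1-yl]oxy}silane | CC1(C)OB(C/C(C)=C/CO[Si](C)(C)C(C)(C)C)OC1(C)C | intermediate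
8 | (1R)-1-lithio-3-methylbut-3-en-1-yl N,N-diisopropylcarbamate, (+)-sparteine complex | C=C(C)C[C@H](OC(=O)N(C(C)C)C(C)C)[Li] | intermediate (not isolated)
9 | lithium {(1R)-1-[(diisopropylcarbamoyl)oxy]-3-methylbut-3-en-1-yl}{(2E)-4-[(tert-butyldimethylsilyl)oxy]-2-methylbut-2-en-1-yl}(pinacolato)borate | C=C(C)C[C@H](OC(=O)N(C(C)C)C(C)C)[B-]1(C/C(C)=C/CO[Si](C)(C)C(C)(C)C)OC(C)(C)C(C)(C)O1.[Li+] | intermediate (not isolated)
10 | tert-butyldimethyl{[(2E,5S)-3,7-dimethyl-5-(4,4,5,5-tetramethyl-1,3,2-dioxaborolan-2-yl)octa-2,7-dien-1-yl]oxy}silane | C=C(C)C[C@H](B1OC(C)(C)C(C)(C)O1)C/C(C)=C/CO[Si](C)(C)C(C)(C)C | intermediate (not isolated)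
11 | (4S,6E)-8-[(tert-butyldimethylsilyl)oxy]-2,6-dimethylocta-1,6-dien-4-ol | C=C(C)C[C@H](O)C/C(C)=C/CO[Si](C)(C)C(C)(C)C | intermediate
12 | (2E,5S)-3,7-dimethylocta-2,7-diene-1,5-diol | C=C(C)C[C@H](O)C/C(C)=C/CO | intermediate
13 | 2,4,6-trihydroxybenzophenone | O=C(c1ccccc1)c1c(O)cc(O)cc1O | starting material
14 | (2,6-dihydroxy-4-{[(2E,5S)-5-hydroxy-3,7-dimethylocta-2,7-dien-1-yl]oxy}phenyl)(phenyl)methanone | C=C(C)C[C@H](O)C/C(C)=C/COc1cc(O)c(C(=O)c2ccccc2)c(O)c1 | target

**Step count.** Total: 7 steps. Longest linear sequence: 6 steps (steps 2–7, from 3).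

**Steps most likely to fail**

Step 5. Deprotonation may occur at the allylic positions of 2 instead of at C5, the enantiotopic hydrogens may be discriminated incompletely, or the 1,2-shift may be slow and give way to oxygen migration. The fallback forms C5–C6 instead, by carbonyl methallylation from the alcohol oxidation level. It sets out from 7: a second chloromethyllithium homologation (BrCH2Cl, n-BuLi, THF, −78 °C → rt) should give tert-butyldimethyl{[(2E)-3-methyl-5-(4,4,5,5-tetramethyl-1,3,2-dioxaborolan-2-yl)pent-2-en-1-yl]oxy}silane F1, and NaOH/H2O2 should convert it into (3E)-5-[(tert-butyldimethylsilyl)oxy]-3-methylpent-3-en-1-ol F2. Iridium-catalysed transfer-hydrogenative methallylation of F2 (3-chloro-2-methylprop-1-ene, cyclometalated Ir–bisphosphine C,O-benzoate catalyst of the antipode that delivers the 5S alcohol, Cs2CO3, THF, heat) should then give 11, where the route is rejoined. The β,γ-unsaturated aldehyde would exist only as a transient metal-bound species, and C5 would be set by catalyst control.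

Step 7. The secondary C5 hydroxyl may be activated in competition, or etherification may occur at an ortho hydroxyl or twice. The fallback replaces the redox condensation by a Williamson etherification and sets out from 12. Chemoselective chlorination of the primary allylic alcohol (MsCl, LiCl, s-collidine, DMF, 0 °C) should give (4S,6E)-8-chloro-2,6-dimethylocta-1,6-dien-4-ol F3. Alkylation of 13 with F3 (K2CO3, acetone, rt, 13 in slight excess) should then take place at the non-chelated 4-OH and come back to the route at 14.

Step 3. Borylcupration may occur with the opposite orientation (boron next to the CH2O carbon) or with incomplete syn selectivity. The fallback sets the regiochemistry by hydrozirconation and sets out from 4. Treatment with excess Cp2Zr(H)Cl (THF, 50 °C, equilibration of zirconium onto the methyl-bearing carbon) and then I2 should give tert-butyl{[(2E)-3-iodobut-2-en-1-yl]oxy}dimethylsilane F4. Iodine–lithium exchange (t-BuLi, Et2O, −78 °C) and trapping with 2-isopropoxy-4,4,5,5-tetramethyl-1,3,2-dioxaborolane should proceed with retention and come back to the route at 5.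

**Further compounds**

F1 | step 5 | tert-butyldimethyl{[(2E)-3-methyl-5-(4,4,5,5-tetramethyl-1,3,2-dioxaborolan-2-yl)pent-2-en-1-yl]oxy}silane | CC1(C)OB(CC/C(C)=C/CO[Si](C)(C)C(C)(C)C)OC1(C)C
F2 | step 5 | (3E)-5-[(tert-butyldimethylsilyl)oxy]-3-methylpent-3-en-1-ol | OCC/C(C)=C/CO[Si](C)(C)C(C)(C)C
F3 | step 7 | (4S,6E)-8-chloro-2,6-dimethylocta-1,6-dien-4-ol | C=C(C)C[C@H](O)C/C(C)=C/CCl
F4 | step 3 | tert-butyl{[(2E)-3-iodobut-2-en-1-yl]oxy}dimethylsilane | C/C(I)=C\CO[Si](C)(C)C(C)(C)C
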